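A small charge of free catalyst, 5.7 µM, opens the starting material in each flask, and the question is how far it gets before it stops.

| setting | ash | maple | alder | beta | delta |
|---|---|---|---|---|---|
| starting material | 10 mM | 10 mM | 15 mM | 10 mM | 10 mM |
| coupling partner | 7.5 mM | 30 mM | 15 mM | 15.0 mM | 15.0 mM |
| protic impurity | 2 mM | 2 mM | 2 mM | 2.00 mM | 2.00 mM |
| free catalyst | 5.7 µM | 5.7 µM | 5.7 µM | 5.7 µM | 5.7 µM |
| second catalyst | 1 mM | 1 mM | 1 mM | 1.0 mM | 1.0 mM |
| temperature | 40 °C | 51 °C | 40 °C | 35 °C | 55 °C |
| remark | run made earlier | run made earlier | run made earlier |  |  |
| time |  |  |  | 2.0 min | 2.0 min |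

- ash (time / s: open intermediate / %, product / %, starting material / %): 10.0: 31, 0, 67; 20.0: 49, 3, 50; 40.0: 69, 0, 30; 80.0: 79, 8, 16
- maple (time / s: open intermediate / %, product / %, starting material / %): 10.0: 40, 1, 56; 15.0: 48, 4, 48; 25.0: 55, 3, 39; 40.0: 57, 13, 34
- alder (time / s: open intermediate / %, product / %, starting material / %): 15.0: 43, 0, 59; 30.0: 57, 3, 40; 40.0: 65, 3, 33; 60.0: 73, 8, 19; 80.0: 72, 13, 18

(each reading ± 1.5 percentage points)

- the flask with the highest amount of open intermediate, in percent of the starting material charged ("all alike" if they lie within 1.5 percentage points) (beta / delta / all alike)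
- final open intermediate, as a percentage of the starting material charged, in beta
- final open intermediate, as a percentage of the starting material charged, in delta



At 80.0 s, ash and alder, both at 40 °C, keep 16% and 18% of their starting material, though alder has twice the coupling partner and a larger charge of starting material. So the percent left does not follow either charge, and we treat the opening as pseudo-first-order: c(starting material) decays with one rate constant k.

But the decay slows. Let L be the natural log of charged over remaining c(starting material). If k fades from its starting value k₀ with a catalyst lifetime τ, integrating k over time gives a finite sum, so L climbs exponentially towards k₀τ. We call this limit the reach. Each equal time step then adds the same fraction of the step before it, and a geometric series gives the limit from 3 equally spaced points.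

Ash, using zero, 40.0 s and 80.0 s, gives a reach of 2.52. Maple, at 51 °C and using 10.0 s, 25.0 s and 40.0 s, gives 1.16, a looser reading, since it rests on small differences. Maple also holds more coupling partner, 30 mM, but ash and alder showed no trace of that charge, so we read the lower reach as the effect of heat.

We run the log of the reach straight in temperature. That gives 3.58 for beta and 0.878 for delta. Delta's starting material should stop near 41.6%, which puts its converted share near 58.4%, and product is part of that share. Beta's converted share tends to about 97.2%, so we commit to beta.

The forecast says beta, with 73% in beta and 40% in delta: “Catalyst death is therefore much more temperature-sensitive”.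

The flask gives beta, with 74.9% in beta and 41.5% in delta.

    free catalyst → spent catalyst B (k = 0.0110 s⁻¹, Ea = 88.0 kJ mol⁻¹)
    starting material + free catalyst → free catalyst + open intermediate (k = 5800 M⁻¹ s⁻¹, Ea = 42.0 kJ mol⁻¹)
    coupling partner + protic impurity → quenched reagent (k = 0.550 M⁻¹ s⁻¹, Ea = 66.0 kJ mol⁻¹)
    coupling partner + catalyst intermediate → second catalyst + product (k = 920 M⁻¹ s⁻¹, Ea = 45.0 kJ mol⁻¹)
    second catalyst + open intermediate ⇌ catalyst intermediate (K = 0.180 M⁻¹, k = 11.0 M⁻¹ s⁻¹, Ea = 38.0 kJ mol⁻¹, ΔH = −13.0 kJ mol⁻¹)
    starting material + free catalyst → spent catalyst A (k = 0.0620 M⁻¹ s⁻¹, Ea = 56.0 kJ mol⁻¹)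
    (constants at 35 °C)

In delta the opening ran while free catalyst lasted: by 1.00 min free catalyst stood at 0.443%, spent catalyst B at 97.9%, and starting material at 37.3%, an L of 0.986, lower than the reach of 2.52 read from ash. Then, with starting material still at 37.2% at 2.00 min, open intermediate fell from 51.1% to 41.5% while product rose from 11.5% to 21.3%. Read at 3.0 min, the same flask has an L of 0.990, with open intermediate at 34.1% and product at 28.7%.

The data come from a simulation from invented constants; scatter was added.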